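Compound numbers are those of the route below. Ring positions carry labdane locants (ring A = C1–C5, C10; ring B = C5–C10; C17 = methylene carbon on C8; C18 = oxygenated carbon on C4; C19 = methyl on C4; C20 = methyl on C10); β is the face of the C10 methyl, α the opposite face.

## Analysis of the target

The target 38 is a 5βH-labdane: a decalin whose ring A holds a C3 ketone and a quaternary C4 (methyl C19, acetoxymethyl C18), and whose ring B holds the C8=C17 exocyclic methylene and, on C9, a five-carbon arm ending in a (13Z)-3-methyl-2-enoic acid. The four stereocentres C4, C5, C10 and C9 are contiguous; C4 and C10 are quaternary and 1,3-related through C5. The C4 methyl, H5, the C10 methyl and the C9 arm are all β, so the ring fusion is cis, while C18 and H9 are α. The β-acetoxy ketone is fragile: with base the acetate is lost, and the free β-hydroxy ketone with its quaternary α-carbon can undergo retro-aldol loss of formaldehyde. The 1,1-disubstituted exocyclic alkene migrates into the ring under strong acid, and the Z-enoic acid can isomerise or deconjugate. The synthesis is hard because the cis fusion is flanked by two quaternary carbons and cannot be corrected by equilibration, because C9 is fixed once the methylene is in place, and because the C8 carbonyl needed on the way has two enolisable neighbours. The strategy rests on ring A: the pattern "C4 methyl, H5 and C10 methyl on one face, C18 on the other" is what a suprafacial [4+2] addition of a (Z)-2-methyl enoate (C4=C5) to an (E)-diene (C10=C1–C2=C3) leaves behind when the ester and the connecting chain are endo, forming C3–C4 and C5–C10 and both rings at once.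

## Retrosynthetic reasoning

**C3 and C18 (38 back to 33).** The C3 ketone is revealed last, by oxidation of 37, so that the β-acetoxy ketone never meets base. The acetate of 37 comes from selective acylation of the primary hydroxyl of dihydroxy acid 35. The acid is freed from ester 34 before any acetate exists. The two ring A oxygens travel together as the isopropylidene acetal of 33, so one group covers both through all basic and organometallic steps.

**C12–C13 (33 back to 29 and 31).** The bond is cut between an sp3 and an sp2 carbon: alkylzinc 32, from iodide 29, is joined to iodoenoate 31, which is made in one step from ynoate 30. The 13Z geometry is carried in by 31 and transferred with retention. Cutting C13=C14 instead would require olefination of a methyl ketone with poor geometric control.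

**C8=C17 and C9–C11 (29 back to 22 and 23).** Iodide 29 comes through alcohol 28 and ester 27 from ketone 26 by carbonyl methylenation. The C9–C11 bond is made by alkylating dienolate 24 with bromoacetate 23, followed by saturation of C6=C7 (25 to 26). The cut is placed on enone 22 and not on the saturated ketone 19, because 19 would enolise towards C7, away from the quaternary C10. In 22 the C7 hydrogens are gone and only C9 can be deprotonated kinetically.

**Enone 22 back to 17.** The C6=C7 bond is introduced through the kinetic enol silane 21 (via enolate 20) of ketone 19. Here the natural preference for C7 is used, not fought. Ketone 19 is the oxidised form of alcohol 18, which is freed from silyl ether 17 once the C8 stereocentre has done its work.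

**Ring A oxygenation (17 back to 13).** Acetal 17 comes from diol 16, and 16 from keto ester 15 by reducing both carbonyls. Keto ester 15 is the hydrogenation product of enone 14, made by allylic oxidation of adduct 13. C3 is the only carbon of 13 with allylic hydrogens, since the other allylic carbon, C10, is quaternary.

**Key disconnection (13 back to 12).** C3–C4 and C5–C10 are cut together. This opens both rings and leaves the acyclic trienoate 12, in which the three ring stereocentres are encoded as two olefin geometries and one silyloxy stereocentre. No other cut of ring A sets C4, C5 and C10 in one step with C4 already carrying its two different substituents.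

**Triene 12 back to 1 and 2.** The diene is finished by joining C1 to C2 (alkenyl iodide 10 with vinylboronate 11). The Z-enoate comes from aldehyde 8 and phosphonate 9, and 8 from oxidative cleavage of the terminal alkene of 6 (via diol 7). The E-iodoalkene of 6 with its methyl (C20) arises from alkyne 4 through alane 5. Ether 4 is the silylated form of alcohol 3, made by joining C9 to C10 in the opening of epoxide 1 by acetylide 2. The single stereocentre of 1 becomes C8.

## Alternatives that were turned down

**Alternative 1:** The C5–C6 bond of ring B is cut. Ring A is then the prochiral dienone A2 (4-methyl-4-substituted cyclohexa-2,5-dienone whose side chain carries the C8 dioxolane and a terminal bis(phenylsulfonyl)methyl group). In the forward step a cinchona-derived bifunctional urea steers the sulfonyl-stabilised carbanion onto one of the two enantiotopic enone arms (6-exo Michael addition), giving the bicyclic enone A1.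
- For it: the absolute configuration comes from a catalyst acting on an achiral substrate. The cis fusion is enforced by geometry, because the chain on C10 can reach C5 only on its own face; in the chosen route endo has to win over exo. The C3 carbonyl is present from the start, so no allylic oxidation is needed. On these three points it is as strong as or stronger than the chosen route.
- Against it: A1 has a bare methylene at C4. The quaternary C4 would need two successive alkylations next to the ring fusion and the bulky C6 bis-sulfone, with no element that secures which group goes α and which β. Both sulfonyl groups must be removed reductively in the presence of an enone, C1=C2 must be saturated, and the C9 problem remains the same.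
- Comparison: the chosen cycloaddition delivers C4 complete and stereodefined from the olefin geometry in the ring-forming step. This outweighs its dependence on one purchased stereocentre and one extra oxidation.

**Alternative 2:** Here C1–C10 is formed while C3–C8 is broken. Ring B pre-exists as the cyclohexene bridge of the bicyclo[2.2.2]octenol A4, and its potassium alkoxide (KH, 18-crown-6) undergoes an anionic oxy-Cope rearrangement to A3, a cis-decalin with the C3 ketone, a complete C4 (C18 as PMB ether) and a C8=C9 methyl enol ether.
- For it: A3 is further advanced than adduct 13. The C3 carbonyl and the finished C4 are in place, and the enol ether is regiodefined towards C9. This answers directly the C7/C9 enolisation problem that costs the chosen route three steps (enol silane, dehydrogenation, re-hydrogenation). On that point it is clearly stronger.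
- Against it: A4 carries four stereocentres, among them the quaternary C4 and a tertiary carbinol whose vinyl group must sit on the side of the C9=C10 bridge. It would come from a Diels–Alder reaction of a 1-methoxycyclohexadiene with a 1,1-disubstituted dienophile, where methyl and oxymethyl have little endo/exo bias, followed by vinyl addition to a hindered bridged ketone from the more crowded face. There is no simple source of absolute configuration, and the [3,3] shift must bond to the methyl-bearing alkene carbon.
- Comparison: the chosen route draws its absolute sense from one cheap stereocentre and its C4 configuration from a Z-olefin. In place of the regiodefined enol ether it offers a C8 oxygen that first controls the cycloaddition and then, through the enone detour, still gives access to C9.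

**Alternative 3:** The C8–C9 bond is cut. Ring B is closed by a Pd(OAc)2/bis(benzylidene)ethylenediamine Alder-ene cycloisomerisation of the 1,7-enyne A6 (ring A with a but-3-ynyl group on C5, an alkenyl ester arm on C10 and a C3 dioxolane), which gives A5 with the C8=C17 methylene and a C11=C12 enoate on C9.
- For it: the exocyclic methylene, the C9–C11 bond and the C9 stereocentre appear in one atom-economic step, with no ketone methylenation and no enolate regiochemistry. For ring B this is shorter than the chosen route.
- Against it: A6 must already contain the cis-related C5 and quaternary C10, so the central stereochemical problem is moved into the substrate synthesis. C4 is again a bare methylene, and later alkylation of the C3 ketone would favour the less hindered C2. Six-membered closure of a 1,7-enyne is slower than the usual five-membered case, and the C9 configuration depends only on the neighbouring quaternary centre. The arm arrives one carbon short with the wrong unsaturation, so conjugate reduction and a Z-selective three-carbon extension are still needed.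
- Comparison: the chosen strategy spends more steps on ring B but settles C4, C5 and C10 together, which neither A5 nor its precursor does.

Key step: step 7

**Remarks before the steps**

- Assumption: epoxide 1 is bought as the single S enantiomer.
- Assumption: the C3 carbinol of 16–18, 20–22, 24–29 and 32–37 is drawn as the expected 3α epimer. Its configuration has no consequence, because C3 ends as a ketone.

## Route

Step 1
Reactants: 1 (S)-2-(but-3-en-1-yl)oxirane; 2 lithium acetylide–ethylenediamine complex
Product: 3 (S)-oct-7-en-1-yn-4-ol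
Conditions: LiC≡CH·H2NCH2CH2NH2 (1.5 equiv), DMSO, 0 °C → rt; H2O
Reagents that add atoms: lithium acetylide–ethylenediamine complex ([Li]C#C.NCCN)
Why: SN2 opening of a terminal epoxide by an acetylide at the unsubstituted carbon; the C–O bond of the stereocentre (future C8) is not touched, so the S configuration of 1 is carried over.

Step 2
Reactants: 3 (S)-oct-7-en-1-yn-4-ol
Product: 4 (S)-tert-butyldimethyl(oct-7-en-1-yn-4-yloxy)silane
Conditions: TBSCl, imidazole, DMF, rt
Reagents that add atoms: tert-butyldimethylsilyl chloride (CC(C)(C)[Si](C)(C)Cl)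
Why: Standard silylation of a secondary alcohol; the bulky silyl ether is the group that will steer step 7 and it tolerates alanes, Me2AlCl and hydride.

Step 3
Reactants: 4 (S)-tert-butyldimethyl(oct-7-en-1-yn-4-yloxy)silane
Product: 6 tert-butyl{[(4S,7E)-8-iodo-7-methylocta-1,7-dien-4-yl]oxy}dimethylsilane, via alkenylalane 5 (not isolated)
Conditions: Me3Al (2.5 equiv), Cp2ZrCl2 (0.25 equiv), CH2Cl2, 0 °C → rt; then I2, THF, −30 → 0 °C
Reagents that add atoms: trimethylaluminium (C[Al](C)C); iodine (II)
Why: Negishi zirconium-catalysed methylalumination adds methyl and aluminium syn across the terminal alkyne with methyl on the internal carbon (future C10 and C20), and iodinolysis with retention gives the E-iodoalkene; the alkyne reacts much faster than the unactivated monosubstituted alkene under Cp2ZrCl2 catalysis.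

Step 4
Reactants: 6 tert-butyl{[(4S,7E)-8-iodo-7-methylocta-1,7-dien-4-yl]oxy}dimethylsilane
Product: 8 (4S,6E)-4-(tert-butyldimethylsilyloxy)-7-iodo-6-methylhept-6-enal, via 1,2-diol 7 (not isolated)
Conditions: OsO4 (2 mol %), NaIO4 (4 equiv), 2,6-lutidine, dioxane/H2O 3:1, rt
Reagents that add atoms: sodium periodate ([Na+].[O-]I(=O)(=O)=O); osmium tetroxide (O=[Os](=O)(=O)=O)
Why: Lemieux–Johnson cleavage; OsO4 should choose the unhindered monosubstituted alkene over the trisubstituted, halogen-deactivated iodoalkene, and 2,6-lutidine suppresses over-oxidation.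

Step 5
Reactants: 8 (4S,6E)-4-(tert-butyldimethylsilyloxy)-7-iodo-6-methylhept-6-enal; 9 methyl 2-[bis(2,2,2-trifluoroethoxy)phosphoryl]propanoate
Product: 10 methyl (2Z,6S,8E)-6-(tert-butyldimethylsilyloxy)-9-iodo-2,8-dimethylnona-2,8-dienoate
Conditions: 9, KN(SiMe3)2 (KHMDS), 18-crown-6, THF, −78 °C; then 8
Reagents that add atoms: methyl 2-[bis(2,2,2-trifluoroethoxy)phosphoryl]propanoate (COC(=O)C(C)P(=O)(OCC(F)(F)F)OCC(F)(F)F)
Why: Still–Gennari olefination; the electron-poor trifluoroethyl phosphonate with a dissociated potassium counter-ion eliminates quickly from the kinetic adduct, which should give the (Z)-2-methyl enoate (future C4=C5, ester cis to C6).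

Step 6
Reactants: 10 methyl (2Z,6S,8E)-6-(tert-butyldimethylsilyloxy)-9-iodo-2,8-dimethylnona-2,8-dienoate; 11 vinylboronic acid pinacol ester
Product: 12 methyl (2Z,6S,8E)-6-(tert-butyldimethylsilyloxy)-2,8-dimethylundeca-2,8,10-trienoate
Conditions: Pd(dppf)Cl2 (5 mol %), K3PO4, THF/H2O, 45 °C
Reagents that add atoms: vinylboronic acid pinacol ester (C=CB1OC(C)(C)C(C)(C)O1)
Why: Suzuki–Miyaura coupling of an alkenyl iodide with a vinylboronate goes with retention, so the diene is E with the chain outside and the C20 methyl inside; the mild base leaves the methyl ester and the Z-enoate alone.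

Step 7
Reactants: 12 methyl (2Z,6S,8E)-6-(tert-butyldimethylsilyloxy)-2,8-dimethylundeca-2,8,10-trienoate
Product: 13 methyl 8β-(tert-butyldimethylsilyloxy)-4β,10β-dimethyl-5βH-decal-1-ene-4α-carboxylate
Conditions: Me2AlCl (1.5 equiv), CH2Cl2, −78 → 0 °C
Reagents that add atoms: none
Why: Concerted, asynchronous, suprafacial [4+2] cycloaddition of the Me2AlCl-complexed (Z)-2-methyl enoate C4=C5 across the diene C10=C1–C2=C3, forming C3–C4 and C5–C10; the closest known reaction type is the Lewis-acid-promoted type 1 intramolecular Diels–Alder reaction of deca-2,7,9-trienoates. Ring A closes as the new cyclohexene (six-membered pericyclic closure that leaves C1=C2), and ring B closes at the same time through the C5–C10 bond as the ring of the four-carbon chain C6–C9, in a chair-like arrangement. C4 is set by the Z geometry: ester and C6 start cis and stay cis, so the C4 methyl ends on the face of H5 and C18 on the other. The C5/C10 relationship follows from the endo transition state: the complexed ester, and with it the cis-placed chain, lies under the diene, and since the chain is the outside and C20 the inside substituent of the E-diene terminus, H5 and the C10 methyl end cis (cis fusion). The absolute sense comes from C8: in the chair of this endo mode C1 is axial on C10, so the silyloxy group must be equatorial, which for the S centre leaves one diene face open, while addition to the other face would put the silyloxy group 1,3-diaxial to C1. The step needs endo over exo selectivity, diene-face selectivity and an intact Z-enoate. Lewis-acid complexation should enlarge the endo preference and the C8 substituent sets the face. The low temperature, with Me2AlCl also acting as proton scavenger, guards against enoate isomerisation and against the [1,5]-hydrogen shift open to a diene with an inside methyl.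

Step 8
Reactants: 13 methyl 8β-(tert-butyldimethylsilyloxy)-4β,10β-dimethyl-5βH-decal-1-ene-4α-carboxylate
Product: 14 methyl 8β-(tert-butyldimethylsilyloxy)-4β,10β-dimethyl-3-oxo-5βH-decal-1-ene-4α-carboxylate
Conditions: CrO3, 3,5-dimethylpyrazole, CH2Cl2, −20 °C
Reagents that add atoms: chromium trioxide (O=[Cr](=O)=O)
Why: Allylic oxidation with the CrO3–3,5-dimethylpyrazole complex; C3 is the only carbon of 13 that bears allylic hydrogens, and oxidation there gives the 3-ketone conjugated with C1=C2, while silyl ether and ester are inert.

Step 9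
Reactants: 14 methyl 8β-(tert-butyldimethylsilyloxy)-4β,10β-dimethyl-3-oxo-5βH-decal-1-ene-4α-carboxylate
Product: 15 methyl 8β-(tert-butyldimethylsilyloxy)-4β,10β-dimethyl-3-oxo-5βH-decalin-4α-carboxylate
Conditions: H2 (1 atm), Pd/C, EtOAc, rt
Reagents that add atoms: none
Why: Catalytic hydrogenation of the disubstituted enone alkene; C1 and C2 become methylenes, so no stereocentre is made, and ketone, ester and silyl ether are untouched.

Step 10
Reactants: 15 methyl 8β-(tert-butyldimethylsilyloxy)-4β,10β-dimethyl-3-oxo-5βH-decalin-4α-carboxylate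
Product: 16 8β-(tert-butyldimethylsilyloxy)-4α-(hydroxymethyl)-4β,10β-dimethyl-5βH-decalin-3α-ol
Conditions: LiAlH4, THF, 0 °C → rt
Reagents that add atoms: none
Why: Hydride reduction of the C3 ketone and the neopentyl C18 ester gives the 1,3-diol; hydride is expected on the β face (axial attack in the ring A chair that has C18 axial), but the C3 configuration does not matter because C3 is re-oxidised in step 26.

Step 11
Reactants: 16 8β-(tert-butyldimethylsilyloxy)-4α-(hydroxymethyl)-4β,10β-dimethyl-5βH-decalin-3α-ol
Product: 17 8β-(tert-butyldimethylsilyloxy)-3α,18-(isopropylidenedioxy)-4β,10β-dimethyl-5βH-decalin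
Conditions: Me2C(OMe)2, PPTS (cat.), CH2Cl2, rt
Reagents that add atoms: 2,2-dimethoxypropane (COC(C)(C)OC)
Why: Acetal exchange closes a six-membered 1,3-dioxane across O3 and O18; one base- and hydride-stable group now masks both ring A oxygens, and the secondary silyl ether survives PPTS.

Step 12
Reactants: 17 8β-(tert-butyldimethylsilyloxy)-3α,18-(isopropylidenedioxy)-4β,10β-dimethyl-5βH-decalin
Product: 18 3α,18-(isopropylidenedioxy)-4β,10β-dimethyl-5βH-decalin-8β-ol
Conditions: TBAF, THF, rt
Reagents that add atoms: none
Why: Fluoride cleaves the Si–O bond; the acetal is inert to fluoride.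

Step 13
Reactants: 18 3α,18-(isopropylidenedioxy)-4β,10β-dimethyl-5βH-decalin-8β-ol
Product: 19 3α,18-(isopropylidenedioxy)-4β,10β-dimethyl-5βH-decalin-8-one
Conditions: Dess–Martin periodinane, NaHCO3, CH2Cl2, rt
Reagents that add atoms: none
Why: Dess–Martin oxidation of the secondary alcohol under buffered conditions that spare the acetal; the C8 stereocentre, having controlled step 7, is removed here.

Step 14
Reactants: 19 3α,18-(isopropylidenedioxy)-4β,10β-dimethyl-5βH-decalin-8-one
Product: 21 3α,18-(isopropylidenedioxy)-4β,10β-dimethyl-8-(trimethylsilyloxy)-5βH-decal-7-ene, via lithium enolate 20 (not isolated)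
Conditions: LiN(iPr)2 (LDA), TMSCl, THF, −78 °C (in situ quench); Et3N, cold NaHCO3 work-up
Reagents that add atoms: chlorotrimethylsilane (C[Si](C)(C)Cl)
Why: Kinetic deprotonation should occur at C7, the α-methylene that is not next to the quaternary C10 (the behaviour of 3,3-disubstituted cyclohexanones), and O-silylation traps that enolate.

Step 15
Reactants: 21 3α,18-(isopropylidenedioxy)-4β,10β-dimethyl-8-(trimethylsilyloxy)-5βH-decal-7-ene
Product: 22 3α,18-(isopropylidenedioxy)-4β,10β-dimethyl-5βH-decal-6-en-8-one
Conditions: Pd(OAc)2 (1.1 equiv), MeCN, rt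
Reagents that add atoms: none
Why: Saegusa–Ito dehydrogenation; palladation at C7 and β-hydride loss from C6 give the C6=C7 enone, which removes the C7 hydrogens so that only C9 can be enolised in the next step.

Step 16
Reactants: 22 3α,18-(isopropylidenedioxy)-4β,10β-dimethyl-5βH-decal-6-en-8-one; 23 methyl bromoacetate
Product: 25 methyl 2-[3α,18-(isopropylidenedioxy)-4β,10β-dimethyl-8-oxo-5βH,9αH-decal-6-en-9-yl]acetate, via lithium dienolate 24 (not isolated)
Conditions: LiN(iPr)2 (LDA), THF, −78 °C; then DMPU, BrCH2CO2Me, −78 → −40 °C
Reagents that add atoms: methyl bromoacetate (COC(=O)CBr)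
Why: Kinetic α′-deprotonation of the enone (C7 is vinylic and the γ-hydrogen on C5 is not removed under kinetic conditions) gives the cross-conjugated dienolate, which the activated halide alkylates at C9; attack is expected on the convex β face of the cis-decalin, anti to the pseudo-axial C10–C1 bond, which places the arm cis to the C10 methyl as in the target.

Step 17
Reactants: 25 methyl 2-[3α,18-(isopropylidenedioxy)-4β,10β-dimethyl-8-oxo-5βH,9αH-decal-6-en-9-yl]acetate
Product: 26 methyl 2-[3α,18-(isopropylidenedioxy)-4β,10β-dimethyl-8-oxo-5βH,9αH-decalin-9-yl]acetate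
Conditions: H2 (1 atm), Pd/C, EtOAc, rt
Reagents that add atoms: none
Why: The enone alkene is the only C=C bond in 25, and the neutral conditions leave the epimerisable C9 centre alone.

Step 18
Reactants: 26 methyl 2-[3α,18-(isopropylidenedioxy)-4β,10β-dimethyl-8-oxo-5βH,9αH-decalin-9-yl]acetate
Product: 27 methyl 3α,18-(isopropylidenedioxy)-13,14,15,16-tetranor-5βH-labd-8(17)-en-12-oate
Conditions: Zn, CH2Br2, TiCl4, THF (pre-formed reagent); then 26, CH2Cl2, 0 °C → rt
Reagents that add atoms: dibromomethane (BrCBr)
Why: Takai–Lombardo methylenation; the non-basic geminal dizinc/titanium reagent converts hindered, enolisable ketones into methylene compounds without epimerising the α-centre and does not attack the ester, and from here C9 is configurationally fixed.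

Step 19
Reactants: 27 methyl 3α,18-(isopropylidenedioxy)-13,14,15,16-tetranor-5βH-labd-8(17)-en-12-oate
Product: 28 3α,18-(isopropylidenedioxy)-13,14,15,16-tetranor-5βH-labd-8(17)-en-12-ol
Conditions: LiAlH4, Et2O, 0 °C
Reagents that add atoms: none
Why: Ester reduction to the primary alcohol; acetal and isolated alkene are inert to hydride.

Step 20
Reactants: 28 3α,18-(isopropylidenedioxy)-13,14,15,16-tetranor-5βH-labd-8(17)-en-12-ol
Product: 29 12-iodo-3α,18-(isopropylidenedioxy)-13,14,15,16-tetranor-5βH-labd-8(17)-ene
Conditions: I2, PPh3, imidazole, CH2Cl2, 0 °C → rt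
Reagents that add atoms: iodine (II)
Why: Appel-type iodination by SN2 displacement at the unhindered primary carbon; the buffered conditions keep the acetal and the exocyclic alkene.

Step 21
Reactants: 30 ethyl but-2-ynoate
Product: 31 ethyl (2Z)-3-iodobut-2-enoate
Conditions: NaI, AcOH, 115 °C
Reagents that add atoms: sodium iodide ([Na+].[I-])
Why: Conjugate hydroiodination of a 2-ynoate; iodide adds to C3 and protonation anti to it gives the Z isomer with iodine cis to the ester.

Step 22
Reactants: 29 12-iodo-3α,18-(isopropylidenedioxy)-13,14,15,16-tetranor-5βH-labd-8(17)-ene; 31 ethyl (2Z)-3-iodobut-2-enoate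
Product: 33 ethyl (13Z)-3α,18-(isopropylidenedioxy)-5βH-labda-8(17),13-dien-15-oate, via alkylzinc iodide 32 (not isolated)
Conditions: Zn dust (activated), LiCl, THF, 40 °C; then 31, Pd(dppf)Cl2 (5 mol %), THF, rt
Reagents that add atoms: ethyl (2Z)-3-iodobut-2-enoate (I/C(C)=C\C(=O)OCC)
Why: Zinc inserts into the primary C–I bond and Negishi sp3–sp2 coupling follows; oxidative addition and reductive elimination keep the alkenyl geometry, so the chain takes the place of iodine cis to the ester (13Z), and the wide-bite-angle ligand favours reductive elimination over β-hydride loss.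

Step 23
Reactants: 33 ethyl (13Z)-3α,18-(isopropylidenedioxy)-5βH-labda-8(17),13-dien-15-oate
Product: 34 ethyl (13Z)-3α,18-dihydroxy-5βH-labda-8(17),13-dien-15-oate
Conditions: AcOH/THF/H2O 3:1:1, 40 °C
Reagents that add atoms: none
Why: Mild acid hydrolysis of the isopropylidene acetal; acetic acid is too weak to move the exocyclic alkene into the ring or to isomerise the enoate.

Step 24
Reactants: 34 ethyl (13Z)-3α,18-dihydroxy-5βH-labda-8(17),13-dien-15-oate
Product: 35 (13Z)-3α,18-dihydroxy-5βH-labda-8(17),13-dien-15-oic acid
Conditions: LiOH, THF/MeOH/H2O, 40 °C; then 1 M HCl to pH 3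
Reagents that add atoms: lithium hydroxide ([Li+].[OH-])
Why: Saponification of the β,β-disubstituted enoate; it is placed here because no base-sensitive group is present yet (C3 is still an alcohol and there is no acetate).

Step 25
Reactants: 35 (13Z)-3α,18-dihydroxy-5βH-labda-8(17),13-dien-15-oic acid
Product: 37 (13Z)-18-acetoxy-3α-hydroxy-5βH-labda-8(17),13-dien-15-oic acid, via mixed anhydride 36 (not isolated)
Conditions: Ac2O (2.5 equiv), pyridine, CH2Cl2, 0 °C; then aq. NaHCO3/THF, rt; then dilute HCl
Reagents that add atoms: acetic anhydride (CC(=O)OC(C)=O)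
Why: Without an acyl-transfer catalyst at 0 °C the primary C18 hydroxyl should be acetylated faster than the secondary C3 hydroxyl, which sits next to the quaternary C4; the carboxyl group is converted into a mixed anhydride that is hydrolysed back during the bicarbonate work-up.

Step 26
Reactants: 37 (13Z)-18-acetoxy-3α-hydroxy-5βH-labda-8(17),13-dien-15-oic acid
Product: 38 (13Z)-18-acetoxy-3-oxo-5βH-labda-8(17),13-dien-15-oic acid
Conditions: Dess–Martin periodinane, CH2Cl2, 0 °C → rt
Reagents that add atoms: none
Why: Dess–Martin oxidation of the remaining secondary alcohol under near-neutral conditions; as the last step it ensures that the β-acetoxy ketone never meets base, and the free acid and both alkenes are inert.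

## Compound list

1 | (S)-2-(but-3-en-1-yl)oxirane | C=CCC[C@H]1CO1 | starting material
2 | lithium acetylide–ethylenediamine complex | [Li]C#C.NCCN | starting material
3 | (S)-oct-7-en-1-yn-4-ol | C=CCC[C@H](O)CC#C | intermediate
4 | (S)-tert-butyldimethyl(oct-7-en-1-yn-4-yloxy)silane | C=CCC[C@H](O[Si](C)(C)C(C)(C)C)CC#C | intermediate
5 | dimethyl[(1E,4S)-4-(tert-butyldimethylsilyloxy)-2-methylocta-1,7-dien-1-yl]alane | C=CCC[C@H](O[Si](C)(C)C(C)(C)C)C/C(C)=C/[Al](C)C | intermediate (not isolated)
6 | tert-butyl{[(4S,7E)-8-iodo-7-methylocta-1,7-dien-4-yl]oxy}dimethylsilane | C=CCC[C@H](O[Si](C)(C)C(C)(C)C)C/C(C)=C/I | intermediate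
7 | (5S,7E)-5-(tert-butyldimethylsilyloxy)-8-iodo-7-methyloct-7-ene-1,2-diol (both C2 epimers) | OCC(O)CC[C@H](O[Si](C)(C)C(C)(C)C)C/C(C)=C/I | intermediate (not isolated)
8 | (4S,6E)-4-(tert-butyldimethylsilyloxy)-7-iodo-6-methylhept-6-enal | O=CCC[C@H](O[Si](C)(C)C(C)(C)C)C/C(C)=C/I | intermediate
9 | methyl 2-[bis(2,2,2-trifluoroethoxy)phosphoryl]propanoate | COC(=O)C(C)P(=O)(OCC(F)(F)F)OCC(F)(F)F | starting material
10 | methyl (2Z,6S,8E)-6-(tert-butyldimethylsilyloxy)-9-iodo-2,8-dimethylnona-2,8-dienoate | COC(=O)/C(C)=C\CC[C@H](O[Si](C)(C)C(C)(C)C)C/C(C)=C/I | intermediate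
11 | vinylboronic acid pinacol ester | C=CB1OC(C)(C)C(C)(C)O1 | starting material
12 | methyl (2Z,6S,8E)-6-(tert-butyldimethylsilyloxy)-2,8-dimethylundeca-2,8,10-trienoate | COC(=O)/C(C)=C\CC[C@H](O[Si](C)(C)C(C)(C)C)C/C(C)=C/C=C | intermediate
13 | methyl 8β-(tert-butyldimethylsilyloxy)-4β,10β-dimethyl-5βH-decal-1-ene-4α-carboxylate | CC(C)(C)[Si](C)(C)O[C@H]1CC[C@H]2[C@](C)(C=CC[C@@]2(C)C(=O)OC)C1 | intermediate
14 | methyl 8β-(tert-butyldimethylsilyloxy)-4β,10β-dimethyl-3-oxo-5βH-decal-1-ene-4α-carboxylate | CC(C)(C)[Si](C)(C)O[C@H]1CC[C@H]2[C@](C)(C=CC(=O)[C@@]2(C)C(=O)OC)C1 | intermediate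
15 | methyl 8β-(tert-butyldimethylsilyloxy)-4β,10β-dimethyl-3-oxo-5βH-decalin-4α-carboxylate | CC(C)(C)[Si](C)(C)O[C@H]1CC[C@H]2[C@](C)(CCC(=O)[C@@]2(C)C(=O)OC)C1 | intermediate
16 | 8β-(tert-butyldimethylsilyloxy)-4α-(hydroxymethyl)-4β,10β-dimethyl-5βH-decalin-3α-ol | CC(C)(C)[Si](C)(C)O[C@H]1CC[C@H]2[C@](C)(CC[C@@H](O)[C@@]2(C)CO)C1 | intermediate
17 | 8β-(tert-butyldimethylsilyloxy)-3α,18-(isopropylidenedioxy)-4β,10β-dimethyl-5βH-decalin | CC(C)(C)[Si](C)(C)O[C@H]1CC[C@H]2[C@](C)(CC[C@H]3OC(C)(C)OC[C@@]23C)C1 | intermediate
18 | 3α,18-(isopropylidenedioxy)-4β,10β-dimethyl-5βH-decalin-8β-ol | O[C@H]1CC[C@H]2[C@](C)(CC[C@H]3OC(C)(C)OC[C@@]23C)C1 | intermediate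
19 | 3α,18-(isopropylidenedioxy)-4β,10β-dimethyl-5βH-decalin-8-one | O=C1CC[C@H]2[C@](C)(CC[C@H]3OC(C)(C)OC[C@@]23C)C1 | intermediate
20 | lithium 7-en-8-olate of 19 | [Li]OC1=CC[C@H]2[C@](C)(CC[C@H]3OC(C)(C)OC[C@@]23C)C1 | intermediate (not isolated)
21 | 3α,18-(isopropylidenedioxy)-4β,10β-dimethyl-8-(trimethylsilyloxy)-5βH-decal-7-ene | C[Si](C)(C)OC1=CC[C@H]2[C@](C)(CC[C@H]3OC(C)(C)OC[C@@]23C)C1 | intermediate
22 | 3α,18-(isopropylidenedioxy)-4β,10β-dimethyl-5βH-decal-6-en-8-one | O=C1C=C[C@H]2[C@](C)(CC[C@H]3OC(C)(C)OC[C@@]23C)C1 | intermediate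
23 | methyl bromoacetate | COC(=O)CBr | starting material
24 | lithium 6,8(9)-dien-8-olate of 22 | [Li]OC1C=C[C@H]2[C@](C)(CC[C@H]3OC(C)(C)OC[C@@]23C)C=1 | intermediate (not isolated)
25 | methyl 2-[3α,18-(isopropylidenedioxy)-4β,10β-dimethyl-8-oxo-5βH,9αH-decal-6-en-9-yl]acetate | O=C1C=C[C@H]2[C@](C)(CC[C@H]3OC(C)(C)OC[C@@]23C)[C@H]1CC(=O)OC | intermediate
26 | methyl 2-[3α,18-(isopropylidenedioxy)-4β,10β-dimethyl-8-oxo-5βH,9αH-decalin-9-yl]acetate | O=C1CC[C@H]2[C@](C)(CC[C@H]3OC(C)(C)OC[C@@]23C)[C@H]1CC(=O)OC | intermediate
27 | methyl 3α,18-(isopropylidenedioxy)-13,14,15,16-tetranor-5βH-labd-8(17)-en-12-oate | C=C1CC[C@H]2[C@](C)(CC[C@H]3OC(C)(C)OC[C@@]23C)[C@H]1CC(=O)OC | intermediate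
28 | 3α,18-(isopropylidenedioxy)-13,14,15,16-tetranor-5βH-labd-8(17)-en-12-ol | C=C1CC[C@H]2[C@](C)(CC[C@H]3OC(C)(C)OC[C@@]23C)[C@H]1CCO | intermediate
29 | 12-iodo-3α,18-(isopropylidenedioxy)-13,14,15,16-tetranor-5βH-labd-8(17)-ene | C=C1CC[C@H]2[C@](C)(CC[C@H]3OC(C)(C)OC[C@@]23C)[C@H]1CCI | intermediate
30 | ethyl but-2-ynoate | CC#CC(=O)OCC | starting material
31 | ethyl (2Z)-3-iodobut-2-enoate | I/C(C)=C\C(=O)OCC | intermediate
32 | [3α,18-(isopropylidenedioxy)-13,14,15,16-tetranor-5βH-labd-8(17)-en-12-yl]zinc iodide | C=C1CC[C@H]2[C@](C)(CC[C@H]3OC(C)(C)OC[C@@]23C)[C@H]1CC[Zn]I | intermediate (not isolated)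
33 | ethyl (13Z)-3α,18-(isopropylidenedioxy)-5βH-labda-8(17),13-dien-15-oate | C=C1CC[C@H]2[C@](C)(CC[C@H]3OC(C)(C)OC[C@@]23C)[C@H]1CC/C(C)=C\C(=O)OCC | intermediate
34 | ethyl (13Z)-3α,18-dihydroxy-5βH-labda-8(17),13-dien-15-oate | C=C1CC[C@H]2[C@](C)(CC[C@@H](O)[C@@]2(C)CO)[C@H]1CC/C(C)=C\C(=O)OCC | intermediate
35 | (13Z)-3α,18-dihydroxy-5βH-labda-8(17),13-dien-15-oic acid | C=C1CC[C@H]2[C@](C)(CC[C@@H](O)[C@@]2(C)CO)[C@H]1CC/C(C)=C\C(=O)O | intermediate
36 | acetic (13Z)-18-acetoxy-3α-hydroxy-5βH-labda-8(17),13-dien-15-oic anhydride | C=C1CC[C@H]2[C@](C)(CC[C@@H](O)[C@@]2(C)COC(C)=O)[C@H]1CC/C(C)=C\C(=O)OC(C)=O | intermediate (not isolated)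
37 | (13Z)-18-acetoxy-3α-hydroxy-5βH-labda-8(17),13-dien-15-oic acid | C=C1CC[C@H]2[C@](C)(CC[C@@H](O)[C@@]2(C)COC(C)=O)[C@H]1CC/C(C)=C\C(=O)O | intermediate
38 | (13Z)-18-acetoxy-3-oxo-5βH-labda-8(17),13-dien-15-oic acid | C=C1CC[C@H]2[C@](C)(CCC(=O)[C@@]2(C)COC(C)=O)[C@H]1CC/C(C)=C\C(=O)O | target

## Step count and weakest steps

Total: 26 steps. Longest linear sequence: 25 steps (steps 1–20 and 22–26, from epoxide 1). Step 21 is a one-step side branch.

**Step 7 (key step).**
- What may go wrong: the cycloaddition may be too slow. It joins the β-carbon of a trisubstituted Z-enoate to the fully substituted diene terminus, two quaternary carbons form 1,3 to each other, and the diene must reach its s-cis form against the inside methyl. A slow closure gives room for Lewis-acid-induced Z-to-E isomerisation of the enoate (which would invert C4), for loss of endo selectivity (trans-fused product) and for desilylation. Simple heating without Lewis acid risks the [1,5]-hydrogen shift of the diene.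
- Fallback (stronger dienophile): from 12, reduction with iBu2AlH (CH2Cl2, −78 °C) would give (2Z,6S,8E)-6-(tert-butyldimethylsilyloxy)-2,8-dimethylundeca-2,8,10-trien-1-ol F1, and MnO2 would oxidise it to the (2Z)-trienal F2. The enal is a far better dienophile and should close with Me2AlCl at −78 °C to the cis-fused 4α-carbaldehyde F3. Pinnick oxidation (NaClO2, NaH2PO4, 2-methylbut-2-ene) would give the 4α-carboxylic acid F4, and TMSCHN2 would return it to 13.

**Step 8.**
- What may go wrong: oxygen may be delivered to the wrong end of the allylic system. Hydrogen abstraction at C3 leaves a radical spread over C1–C3, and capture at C1 would give the transposed ketone with the alkene moved to C2=C3; both ends are neopentyl and similarly hindered.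
- Fallback (pericyclic mechanism that cannot transpose): from 13, SeO2 (cat.) with t-BuOOH in CH2Cl2 would react by an ene reaction followed by a [2,3]-sigmatropic shift, which returns oxygen to the carbon that lost hydrogen. This gives methyl 8β-(tert-butyldimethylsilyloxy)-3-hydroxy-4β,10β-dimethyl-5βH-decal-1-ene-4α-carboxylate F5 (either C3 epimer), and Dess–Martin oxidation of it leads to 14.

**Step 16.**
- What may go wrong: facial selectivity at C9 may be poor or reversed, because the β face, although convex, carries the C10 methyl next to C9. Deprotonation at the neopentyl C9 may also be incomplete.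
- Fallback (same facial bias used in the opposite sense, applicable if the electrophile prefers the α face): from 22, dienolate 24 is added to methyl glyoxylate to give the aldol adduct F6 (methyl 2-hydroxy-2-[3α,18-(isopropylidenedioxy)-4β,10β-dimethyl-8-oxo-5βH-decal-6-en-9-yl]acetate). Dehydration with the Burgess reagent gives the 9(11)-alkylidene keto ester F7. Hydrogenation over Pd/C then reduces C6=C7 and C9=C11; hydrogen should reach C9 from the α face that the electrophile had preferred, which gives 26 with the arm β.

**Step 25.**
- What may go wrong: over-acetylation at C3 or incomplete conversion, since both hydroxyls are neopentyl-type and differ only as primary and secondary.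
- Fallback (steric differentiation by a bulky silyl group): from 35, TBDPSCl and imidazole would silylate only the primary hydroxyl, giving (13Z)-18-(tert-butyldiphenylsilyloxy)-3α-hydroxy-5βH-labda-8(17),13-dien-15-oic acid F8; a silyl ester formed at the carboxyl group falls off on work-up. Dess–Martin oxidation gives the 3-ketone F9, HF·pyridine (acidic, so no retro-aldol) frees (13Z)-18-hydroxy-3-oxo-5βH-labda-8(17),13-dien-15-oic acid F10, and Ac2O/pyridine on the single hydroxyl gives 38.

## Further compounds

F1 | step 7 | (2Z,6S,8E)-6-(tert-butyldimethylsilyloxy)-2,8-dimethylundeca-2,8,10-trien-1-ol | OC/C(C)=C\CC[C@H](O[Si](C)(C)C(C)(C)C)C/C(C)=C/C=C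
F2 | step 7 | (2Z,6S,8E)-6-(tert-butyldimethylsilyloxy)-2,8-dimethylundeca-2,8,10-trienal | O=C/C(C)=C\CC[C@H](O[Si](C)(C)C(C)(C)C)C/C(C)=C/C=C
F3 | step 7 | 8β-(tert-butyldimethylsilyloxy)-4β,10β-dimethyl-5βH-decal-1-ene-4α-carbaldehyde | CC(C)(C)[Si](C)(C)O[C@H]1CC[C@H]2[C@](C)(C=CC[C@@]2(C)C=O)C1
F4 | step 7 | 8β-(tert-butyldimethylsilyloxy)-4β,10β-dimethyl-5βH-decal-1-ene-4α-carboxylic acid | CC(C)(C)[Si](C)(C)O[C@H]1CC[C@H]2[C@](C)(C=CC[C@@]2(C)C(=O)O)C1
F5 | step 8 | methyl 8β-(tert-butyldimethylsilyloxy)-3-hydroxy-4β,10β-dimethyl-5βH-decal-1-ene-4α-carboxylate (C3 epimers) | CC(C)(C)[Si](C)(C)O[C@H]1CC[C@H]2[C@](C)(C=CC(O)[C@@]2(C)C(=O)OC)C1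
F6 | step 16 | methyl 2-hydroxy-2-[3α,18-(isopropylidenedioxy)-4β,10β-dimethyl-8-oxo-5βH-decal-6-en-9-yl]acetate (epimers at C9 and C11) | O=C1C=C[C@H]2[C@](C)(CC[C@H]3OC(C)(C)OC[C@@]23C)C1C(O)C(=O)OC
F7 | step 16 | methyl 2-[3α,18-(isopropylidenedioxy)-4β,10β-dimethyl-8-oxo-5βH-decal-6-en-9-ylidene]acetate (either alkene geometry) | O=C1C=C[C@H]2[C@](C)(CC[C@H]3OC(C)(C)OC[C@@]23C)C1=CC(=O)OC
F8 | step 25 | (13Z)-18-(tert-butyldiphenylsilyloxy)-3α-hydroxy-5βH-labda-8(17),13-dien-15-oic acid | C=C1CC[C@H]2[C@](C)(CC[C@@H](O)[C@@]2(C)CO[Si](c3ccccc3)(c3ccccc3)C(C)(C)C)[C@H]1CC/C(C)=C\C(=O)O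
F9 | step 25 | (13Z)-18-(tert-butyldiphenylsilyloxy)-3-oxo-5βH-labda-8(17),13-dien-15-oic acid | C=C1CC[C@H]2[C@](C)(CCC(=O)[C@@]2(C)CO[Si](c3ccccc3)(c3ccccc3)C(C)(C)C)[C@H]1CC/C(C)=C\C(=O)O
F10 | step 25 | (13Z)-18-hydroxy-3-oxo-5βH-labda-8(17),13-dien-15-oic acid | C=C1CC[C@H]2[C@](C)(CCC(=O)[C@@]2(C)CO)[C@H]1CC/C(C)=C\C(=O)O
A1 | alternative 1 | cis-fused 8,8-(ethylenedioxy)-10β-methyl-6,6-bis(phenylsulfonyl)-5βH-decal-1-en-3-one | C12(OCCO1)CC(S(=O)(=O)c1ccccc1)(S(=O)(=O)c1ccccc1)[C@H]3[C@](C)(C=CC(=O)C3)C2
A2 | alternative 1 | 4-{[2-(2,2-bis(phenylsulfonyl)ethyl)-1,3-dioxolan-2-yl]methyl}-4-methylcyclohexa-2,5-dien-1-one (achiral) | CC1(CC2(CC(S(=O)(=O)c3ccccc3)S(=O)(=O)c3ccccc3)OCCO2)C=CC(=O)C=C1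
A3 | alternative 2 | 8-methoxy-18-(4-methoxybenzyloxy)-4β,10β-dimethyl-5βH-decal-8-en-3-one | C1=C(OC)CC[C@H]2[C@]1(C)CCC(=O)[C@@]2(C)COCc1ccc(OC)cc1
A4 | alternative 2 | 1-methoxy-3-[(4-methoxybenzyloxy)methyl]-3,5-dimethyl-2-vinylbicyclo[2.2.2]oct-5-en-2-ol (vinyl and C3 methyl on the side of the alkene bridge) | C=C[C@]1(O)[C@@](C)(COCc3ccc(OC)cc3)[C@H]2CC[C@]1(OC)C=C2C
A5 | alternative 3 | methyl (E)-3-[3,3-(ethylenedioxy)-10β-methyl-8-methylene-5βH,9αH-decalin-9-yl]acrylate | C=C1CC[C@H]2[C@](C)(CCC3(OCCO3)C2)[C@H]1/C=C/C(=O)OC
A6 | alternative 3 | methyl (E)-4-[2-(but-3-yn-1-yl)-4,4-(ethylenedioxy)-1-methylcyclohexyl]but-3-enoate (butynyl and alkenyl arms cis) | C#CCC[C@H]2[C@](C)(CCC3(OCCO3)C2)/C=C/CC(=O)OC
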